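Blue holds half the Q of ochre at the same cL, so this pair has a zero on its scale: equal readings mean order zero in Q.

in all of them: G 0.00400 M
- ochre: L 0.400 M; Q 1.00 M
- blue: L 0.400 M; Q 0.500 M
- violet: L 0.200 M; Q 1.00 M
- green: L 0.200 M; Q 0.330 M; time 91 h

| ochre run: time / h | ochre run: [X] / M | blue run: time / h | blue run: [X] / M | violet run: time / h | violet run: [X] / M |
|---|---|---|---|---|---|
| 3.6 | 0.0270 | 3.6 | 0.0272 | 3.6 | 0.0169 |
| 6.9 | 0.0481 | 6.9 | 0.0485 | 6.9 | 0.0299 |
| 13 | 0.0888 | 13 | 0.0901 | 13 | 0.0548 |
| 25 | 0.1540 | 25 | 0.1584 | 25 | 0.0932 |
| 48 | 0.2426 | 48 | 0.2563 | 48 | 0.1327 |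
| 91 | 0.3221 | 91 | 0.3499 | 91 | 0.1656 |

(readings scatter by 0.001 M)

1. reaction order in [L] at the outset, round the charge of the ochre run, defined at two percent of the L turned into X (one fixed amount of X, the same in the runs compared)
2. reaction order in [Q] at the outset, round the charge of the ochre run, defined at two percent of the L turned into X
3. X in the green run at 91 h, as a share of the L charged

- Overall: L + Q -> X, with G as catalyst.
- Constant volume, constant temperature.
- A reading of a species includes what of it is bound.
- An order is taken over about fifteen percent of the charge, up and down.

At 3.6 h the readings are 0.0272 M for blue and 0.0270 M for ochre, an order in Q of −0.0106 with a scatter near 0.0756, which cannot be told from zero. But violet, with half the L of ochre, stands below ochre at that time by a factor 1.60, between 1 for saturated G and 2 for free G. A saturation law, rate proportional to cL/(1 + K·cL), then gives K = 1.68 /M and a local order in L of 0.598 at the ochre charge.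

Integrated, that law says Φ = ln(cL at the start/cL) + K·(cL at the start − cL) grows in step with time while G stays whole. So ochre and blue, with one charge of L, should share one Φ at 91 h, which is a second zero. But ochre reads 2.18 and blue 2.67, and blue, with less Q, is ahead. A measure of what Q each run has held is the Q-dose, the time integral of cQ, with cQ falling as cX rises; over 91 h it comes to a mean cQ of 0.794 M for ochre and 0.281 M for blue. The dose price, the fall of Φ per unit of Q-dose between these two runs, is 0.0105 /M/h.

In the green run L is the limiting reagent, at 0.200 M against 0.330 M of Q. Borrowing from violet, with the same L charge, its mean cX of 0.113 M puts the mean cQ of the green run over 91 h at 0.217 M. The price then gives Φ = 2.73, and so a share of about 91.1%.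

The forecast gives 0.57 (0.46 to 0.69), 0 (−0.1 to 0.1) and 91.5% (87% to 95%), taking the late lag to suggest that “Q slowly kills the catalyst”; its order in L lies below this reckoning's and its share above.

The simulation gives 0.52, 0.011 and 92.3%.

    G + L → GL (23.29 /M/h)
    GL + Q → Ja (232.6 /M/h)
    Ja → X + G (9.684 /h)
    G + Zu → Xi
    G + Q → Xi + Q (0.01663 /M/h)

In the green run Zu took 0.00233 M of G at the outset, leaving 1.67 mM to turn through GL and Ja. For 91 h that cycle ran while G + Q → Xi + Q drew G away, and at the end 0.145 M of the Q charged had not become X. The green share means Φ = 2.88, which is 0.150 above what the dose price gave. Violet, at a mean cQ of 0.887 M, reads 2.04 at 91 h, where the dose price gives 2.09.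

The earlier runs and the new flask are simulated with constants of no real substance; scatter was added.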